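**Retrosynthetic overview**

- Last disconnections: the C3 ester (alcohol plus (2E,4E)-octa-2,4-dienoic acid) and the acid-labile groups on N1 and on the C5' oxygen.
- Key disconnection: C3=C4 (ring A) and C1'=C2' (side chain) are formed in one metathesis cascade that opens a cyclobutene. The partners are an N-acyl bicyclo[4.2.0]oct-7-en-2-yl amine carrying a D-alanine-derived 2-silyloxy-1-alkene, and the silyl ether of (R)-oct-1-en-5-ol.
- Feature used: on ring B (C4a, C5, C6, C7, C8, C8a) the bonds C4a–C4 and C5–C1' are vicinal and cis, and N1 on C8a is cis to both. C4 and C1' can therefore be stored as the CH=CH of a cyclobutene cis-fused to ring B.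
- Ring order: ring B is bought as cyclohex-2-en-1-one, the auxiliary cyclobutene is fused on photochemically, N1 is attached by reductive amination, and ring A is closed last, as the cyclobutene is consumed.

Key step: step 9

Remark: the photoadduct of step 1 is racemic. D-Alanine acts as the resolving partner in step 2, so at most half of the ketone is carried on and the diastereomer from the mirror-image ketone is discarded. Target atoms are numbered as in decahydroquinoline (N1, C2 to C8a, side chain C1' to C8'); names of intermediates before step 9 use bicyclo[4.2.0]octene numbering.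

**Route**

Step 1
Reactants: 1 cyclohex-2-en-1-one
Product: 2 cis-bicyclo[4.2.0]oct-7-en-2-one (racemate; the (1S,6R) enantiomer is the one carried on)
Conditions: HC≡CH (saturated solution, slow stream), hν (λ > 340 nm), CH2Cl2, −40 °C, stopped at partial conversion
Reagents that add atoms: acetylene, C#C
Why: Enone–alkyne [2+2] photocycloaddition through the enone triplet and a 1,4-biradical gives the cyclobutene directly, the four-membered ring can only close cis on the six-membered ring so C1 and C6 are set cis (as a racemate), and long-wavelength light with a stop at partial conversion limits secondary photochemistry of the β,γ-unsaturated ketone.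

Step 2
Reactants: 2 cis-bicyclo[4.2.0]oct-7-en-2-one; 3 methyl D-alaninate hydrochloride
Product: 5 methyl (2R)-2-{[(1S,2R,6R)-bicyclo[4.2.0]oct-7-en-2-yl]amino}propanoate, via imine 4 (not isolated)
Conditions: Et3N, AcOH, NaBH(OAc)3, ClCH2CH2Cl, rt; chromatographic removal of the diastereomer from the (1R,6S) ketone
Reagents that add atoms: none
Why: Reductive amination with an acyloxyborohydride, in which the iminium form of 4 takes hydride on its convex face, anti to the cyclobutene, so that N ends cis to the four-membered ring (2R in the 1S,6R series); the alanine centre is untouched under the weakly acidic conditions and, because D-alanine is one enantiomer, the two ketone enantiomers give separable diastereomers.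

Step 3
Reactants: 5 methyl (2R)-2-{[(1S,2R,6R)-bicyclo[4.2.0]oct-7-en-2-yl]amino}propanoate
Product: 6 methyl (2R)-2-{[(benzyloxy)carbonyl][(1S,2R,6R)-bicyclo[4.2.0]oct-7-en-2-yl]amino}propanoate
Conditions: CbzCl, i-Pr2NEt, CH2Cl2, 0 → 40 °C
Reagents that add atoms: benzyl chloroformate, O=C(Cl)OCc1ccccc1
Why: N-Acylation of a hindered di-sec-alkyl amine calls for the acid-chloride reactivity of a chloroformate (Boc2O would be too slow on this nitrogen), no stereocentre is touched, and the benzyl carbamate makes N1 non-basic for the later organometallic and metathesis steps.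

Step 4
Reactants: 6 methyl (2R)-2-{[(benzyloxy)carbonyl][(1S,2R,6R)-bicyclo[4.2.0]oct-7-en-2-yl]amino}propanoate
Product: 7 benzyl N-[(1S,2R,6R)-bicyclo[4.2.0]oct-7-en-2-yl]-N-{(2R)-1-[methoxy(methyl)amino]-1-oxopropan-2-yl}carbamate
Conditions: MeNHOMe·HCl, i-PrMgCl, THF, −20 → 0 °C; then H2O
Reagents that add atoms: N,O-dimethylhydroxylamine hydrochloride, CNOC.Cl
Why: Weinreb amidation of the methyl ester by the chloromagnesium amide of N,O-dimethylhydroxylamine is mild enough to leave the α-stereocentre, the carbamate and the cyclobutene alone, and it opens a titanium-free way to the enol ether, since Cp2Ti=CH2-type ester methylenation reagents are themselves metathesis initiators for strained cyclobutenes.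

Step 5
Reactants: 7 benzyl N-[(1S,2R,6R)-bicyclo[4.2.0]oct-7-en-2-yl]-N-{(2R)-1-[methoxy(methyl)amino]-1-oxopropan-2-yl}carbamate
Product: 9 benzyl N-[(1S,2R,6R)-bicyclo[4.2.0]oct-7-en-2-yl]-N-[(2R)-3-oxobutan-2-yl]carbamate, via magnesium hemiaminal 8 (not isolated)
Conditions: MeMgBr, THF, −78 → 0 °C; then H2O
Reagents that add atoms: methylmagnesium bromide, C[Mg]Br
Why: Weinreb ketone synthesis, in which the chelated tetrahedral adduct 8 resists a second addition and collapses to the methyl ketone only on work-up, while the N,N-disubstituted α-amino ketone keeps its configuration under these non-equilibrating conditions.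

Step 6
Reactants: 9 benzyl N-[(1S,2R,6R)-bicyclo[4.2.0]oct-7-en-2-yl]-N-[(2R)-3-oxobutan-2-yl]carbamate
Product: 11 benzyl N-[(1S,2R,6R)-bicyclo[4.2.0]oct-7-en-2-yl]-N-{(2R)-3-[(triethylsilyl)oxy]but-3-en-2-yl}carbamate (fragment 1), via lithium enolate 10 (not isolated)
Conditions: Et3SiCl, then LiN(SiMe3)2 (internal quench), THF, −78 °C
Reagents that add atoms: chlorotriethylsilane, CC[Si](Cl)(CC)CC
Why: Kinetic enolisation of the methyl ketone removes a proton from the unhindered CH3 and not from the N-substituted methine, whose C–H is held in the carbamate plane by A(1,3) strain, and immediate O-silylation gives the terminal 2-silyloxy alkene with C2 intact and before the enolate can attack the carbamate.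

Step 7
Reactants: 12 (2R)-2-propyloxirane
Product: 13 (5R)-oct-1-en-5-ol
Conditions: CH2=CHCH2MgBr, CuI (10 mol%), THF, −40 → 0 °C; then H2O
Reagents that add atoms: allylmagnesium bromide, C=CC[Mg]Br
Why: Copper-catalysed Grignard opening of a terminal epoxide is an SN2 attack at the CH2 carbon, so the stereocentre is not touched and stays R.

Step 8
Reactants: 13 (5R)-oct-1-en-5-ol
Product: 14 tert-butyl(dimethyl){[(5R)-oct-1-en-5-yl]oxy}silane (fragment 2)
Conditions: TBSCl, imidazole, DMF, rt
Reagents that add atoms: tert-butyldimethylsilyl chloride, CC(C)(C)[Si](C)(C)Cl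
Why: Standard silylation of a secondary alcohol, which keeps the C5' hydroxyl distinct from the C3 hydroxyl that is acylated in step 13.

Step 9
Reactants: 11 benzyl N-[(1S,2R,6R)-bicyclo[4.2.0]oct-7-en-2-yl]-N-{(2R)-3-[(triethylsilyl)oxy]but-3-en-2-yl}carbamate; 14 tert-butyl(dimethyl){[(5R)-oct-1-en-5-yl]oxy}silane
Product: 15 benzyl (2R,4aR,5R,8aR)-5-[(1E,5R)-5-{[tert-butyl(dimethyl)silyl]oxy}oct-1-en-1-yl]-2-methyl-3-[(triethylsilyl)oxy]-4a,5,6,7,8,8a-hexahydroquinoline-1(2H)-carboxylate
Conditions: RuCl2(H2IMes)(=CH-C6H4-2-O-i-Pr) (second-generation Hoveyda-Grubbs catalyst, 10 mol%), 14 (3 equiv), toluene, 60 °C, slow addition of 11 (5 mM final), argon sparge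
Reagents that add atoms: none
Why: Proposed new method: a ruthenium alkylidene, formed from the catalyst and the excess of 14, adds to the strained C4=C1' bond of the cyclobutene and cycloreverts, and the release of ring strain makes this opening irreversible and leaves the two former cyclobutene carbons as alkene or alkylidene ends held cis on ring B. The closest known reactions are ring-opening/ring-closing/cross metathesis of fused cyclobutenes that carry ordinary alkene tethers and, separately, ring-closing metathesis of an alkene onto a 2-silyloxy or 2-alkoxy 1-alkene; what is new is the use of the enol ether as the ring-closing acceptor inside the cyclobutene cascade. Ring A closes by six-membered ring-closing metathesis of the C4 alkylidene onto the CH2 terminus of the silyl enol ether (C3=C4 forms and the CH2 leaves on ruthenium), while the C1' end is capped by cross-metathesis with 14 (C1'=C2' forms), and because every acyclic alkene made on the way stays metathesis-active, either regiochemistry of the first opening drains into 15 with loss of one ethene. No stereocentre is created: C2, C4a, C5 and C8a come unchanged from 11, the cis fusion of the cyclobutene becomes the cis C4a/C5 relationship, the cis A/B fusion follows from N1 having been placed cis to C4 in step 2, and the geometry of C1'=C2' (E expected) is irrelevant because step 12 hydrogenates it. The step needs site selectivity between the two ends and chemoselectivity against ring-opening oligomerisation; the first is secured because only the C4 end reaches the enol ether through a fused six-membered ring (the C1' end could only close a bridged seven-membered ring across C5 and C8a, which requires a 1,3-diaxial conformer), the second by slow addition of 11 to a dilute solution that holds 14 in excess. The benzyl carbamate keeps N1 from binding ruthenium, and the 1,1-disubstituted silyl enol ether is too hindered at its substituted carbon to be turned into an inert ruthenium oxycarbene.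

Step 10
Reactants: 15 benzyl (2R,4aR,5R,8aR)-5-[(1E,5R)-5-{[tert-butyl(dimethyl)silyl]oxy}oct-1-en-1-yl]-2-methyl-3-[(triethylsilyl)oxy]-4a,5,6,7,8,8a-hexahydroquinoline-1(2H)-carboxylate
Product: 16 benzyl (2R,4aS,5R,8aR)-5-[(1E,5R)-5-{[tert-butyl(dimethyl)silyl]oxy}oct-1-en-1-yl]-2-methyl-3-oxooctahydroquinoline-1(2H)-carboxylate
Conditions: AcOH/THF/H2O (3:1:1), rt, short reaction time
Reagents that add atoms: none
Why: Acid-catalysed hydrolysis of the silyl enol ether (protonation at C4, then loss of the silyl group from oxygen) frees the C3 ketone much faster than the weak acid attacks the secondary alkyl silyl ether or the carbamate, and C2 is not epimerised because no base is present and C4a is not enolisable.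

Step 11
Reactants: 16 benzyl (2R,4aS,5R,8aR)-5-[(1E,5R)-5-{[tert-butyl(dimethyl)silyl]oxy}oct-1-en-1-yl]-2-methyl-3-oxooctahydroquinoline-1(2H)-carboxylate
Product: 17 benzyl (2R,3R,4aS,5R,8aR)-5-[(1E,5R)-5-{[tert-butyl(dimethyl)silyl]oxy}oct-1-en-1-yl]-3-hydroxy-2-methyloctahydroquinoline-1(2H)-carboxylate
Conditions: LiBH(s-Bu)3, THF, −78 °C; then H2O
Reagents that add atoms: none
Why: Bulky trialkylborohydride reduction, in which the reagent reaches C3 from the face away from the neighbouring C2 methyl (pushed out of the ring plane by A(1,3) strain with the carbamate), so the new hydroxyl ends cis to the methyl (3R), as is established for N-acyl 2-alkylpiperidin-3-ones.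

Step 12
Reactants: 17 benzyl (2R,3R,4aS,5R,8aR)-5-[(1E,5R)-5-{[tert-butyl(dimethyl)silyl]oxy}oct-1-en-1-yl]-3-hydroxy-2-methyloctahydroquinoline-1(2H)-carboxylate
Product: 19 tert-butyl (2R,3R,4aS,5S,8aR)-5-[(5R)-5-{[tert-butyl(dimethyl)silyl]oxy}octyl]-3-hydroxy-2-methyloctahydroquinoline-1(2H)-carboxylate, via amino alcohol 18 (not isolated)
Conditions: H2 (1 atm), Pd/C (10 wt%), Boc2O, EtOAc, rt, then 45 °C after hydrogen uptake
Reagents that add atoms: di-tert-butyl dicarbonate, CC(C)(C)OC(=O)OC(=O)OC(C)(C)C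
Why: Heterogeneous hydrogenation saturates C1'=C2' and hydrogenolyses the benzyl carbamate, and the liberated ring amine 18, less hindered than the acyclic amine of step 3, is trapped in the same flask as the tert-butyl carbamate, so that only the C3 hydroxyl is free for acylation and the nitrogen group can later leave under acid.

Step 13
Reactants: 19 tert-butyl (2R,3R,4aS,5S,8aR)-5-[(5R)-5-{[tert-butyl(dimethyl)silyl]oxy}octyl]-3-hydroxy-2-methyloctahydroquinoline-1(2H)-carboxylate; 20 (2E,4E)-octa-2,4-dienoic acid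
Product: 22 tert-butyl (2R,3R,4aS,5S,8aR)-5-[(5R)-5-{[tert-butyl(dimethyl)silyl]oxy}octyl]-2-methyl-3-{[(2E,4E)-octa-2,4-dienoyl]oxy}octahydroquinoline-1(2H)-carboxylate, via mixed anhydride 21 (not isolated)
Conditions: 20, 2,4,6-trichlorobenzoyl chloride, Et3N, THF, rt; then 19, DMAP, toluene, rt
Reagents that add atoms: none
Why: Yamaguchi esterification, in which DMAP attacks the mixed anhydride 21 at the unhindered dienoyl carbonyl and the acylpyridinium acylates the hindered secondary C3 alcohol with retention at C3 and without moving the 2E,4E double bonds.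

Step 14
Reactants: 22 tert-butyl (2R,3R,4aS,5S,8aR)-5-[(5R)-5-{[tert-butyl(dimethyl)silyl]oxy}octyl]-2-methyl-3-{[(2E,4E)-octa-2,4-dienoyl]oxy}octahydroquinoline-1(2H)-carboxylate
Product: 23 (2R,3R,4aS,5S,8aR)-5-[(5R)-5-hydroxyoctyl]-2-methyldecahydroquinolin-3-yl (2E,4E)-octa-2,4-dienoate (target)
Conditions: TFA/H2O (9:1), 0 °C → rt; then cold aq. NaHCO3
Reagents that add atoms: none
Why: Acidolysis removes the tert-butyl carbamate (as 2-methylpropene and carbon dioxide) and the silyl ether in one operation, the dienoate ester is stable to acid, and a brief cold bicarbonate work-up frees the amine without giving time for O-to-N acyl shift.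

**Compound list**

1 | cyclohex-2-en-1-one | O=C1C=CCCC1 | starting material
2 | cis-bicyclo[4.2.0]oct-7-en-2-one (racemate; the (1S,6R) enantiomer, which is carried on, is drawn) | O=C1CCC[C@@H]2C=C[C@H]12 | intermediate
3 | methyl D-alaninate hydrochloride | C[C@@H](N)C(=O)OC.Cl | starting material
4 | methyl (2R)-2-{[(1S,6R)-bicyclo[4.2.0]oct-7-en-2-ylidene]amino}propanoate (formed together with its (1R,6S) diastereomer) | COC(=O)[C@@H](C)N=C1CCC[C@@H]2C=C[C@H]12 | intermediate (not isolated)
5 | methyl (2R)-2-{[(1S,2R,6R)-bicyclo[4.2.0]oct-7-en-2-yl]amino}propanoate | COC(=O)[C@@H](C)N[C@@H]1CCC[C@@H]2C=C[C@H]12 | intermediate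
6 | methyl (2R)-2-{[(benzyloxy)carbonyl][(1S,2R,6R)-bicyclo[4.2.0]oct-7-en-2-yl]amino}propanoate | COC(=O)[C@@H](C)N(C(=O)OCc1ccccc1)[C@@H]1CCC[C@@H]2C=C[C@H]12 | intermediate
7 | benzyl N-[(1S,2R,6R)-bicyclo[4.2.0]oct-7-en-2-yl]-N-{(2R)-1-[methoxy(methyl)amino]-1-oxopropan-2-yl}carbamate | CON(C)C(=O)[C@@H](C)N(C(=O)OCc1ccccc1)[C@@H]1CCC[C@@H]2C=C[C@H]12 | intermediate
8 | bromomagnesium alkoxide of the tetrahedral adduct of 7 and MeMgBr (new carbinol centre undefined) | CON(C)C(C)(O[Mg]Br)[C@@H](C)N(C(=O)OCc1ccccc1)[C@@H]1CCC[C@@H]2C=C[C@H]12 | intermediate (not isolated)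
9 | benzyl N-[(1S,2R,6R)-bicyclo[4.2.0]oct-7-en-2-yl]-N-[(2R)-3-oxobutan-2-yl]carbamate | CC(=O)[C@@H](C)N(C(=O)OCc1ccccc1)[C@@H]1CCC[C@@H]2C=C[C@H]12 | intermediate
10 | lithium but-1-en-2-olate derived from 9 by loss of a CH3 proton | [Li]OC(=C)[C@@H](C)N(C(=O)OCc1ccccc1)[C@@H]1CCC[C@@H]2C=C[C@H]12 | intermediate (not isolated)
11 | benzyl N-[(1S,2R,6R)-bicyclo[4.2.0]oct-7-en-2-yl]-N-{(2R)-3-[(triethylsilyl)oxy]but-3-en-2-yl}carbamate (fragment 1) | C=C(O[Si](CC)(CC)CC)[C@@H](C)N(C(=O)OCc1ccccc1)[C@@H]1CCC[C@@H]2C=C[C@H]12 | intermediate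
12 | (2R)-2-propyloxirane ((R)-1,2-epoxypentane) | CCC[C@@H]1CO1 | starting material
13 | (5R)-oct-1-en-5-ol | C=CCC[C@H](O)CCC | intermediate
14 | tert-butyl(dimethyl){[(5R)-oct-1-en-5-yl]oxy}silane (fragment 2) | C=CCC[C@H](O[Si](C)(C)C(C)(C)C)CCC | intermediate
15 | benzyl (2R,4aR,5R,8aR)-5-[(1E,5R)-5-{[tert-butyl(dimethyl)silyl]oxy}oct-1-en-1-yl]-2-methyl-3-[(triethylsilyl)oxy]-4a,5,6,7,8,8a-hexahydroquinoline-1(2H)-carboxylate | CC[Si](CC)(CC)OC1=C[C@H]2[C@@H](/C=C/CC[C@H](O[Si](C)(C)C(C)(C)C)CCC)CCC[C@H]2N(C(=O)OCc3ccccc3)[C@@H]1C | intermediate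
16 | benzyl (2R,4aS,5R,8aR)-5-[(1E,5R)-5-{[tert-butyl(dimethyl)silyl]oxy}oct-1-en-1-yl]-2-methyl-3-oxooctahydroquinoline-1(2H)-carboxylate | O=C1C[C@H]2[C@@H](/C=C/CC[C@H](O[Si](C)(C)C(C)(C)C)CCC)CCC[C@H]2N(C(=O)OCc3ccccc3)[C@@H]1C | intermediate
17 | benzyl (2R,3R,4aS,5R,8aR)-5-[(1E,5R)-5-{[tert-butyl(dimethyl)silyl]oxy}oct-1-en-1-yl]-3-hydroxy-2-methyloctahydroquinoline-1(2H)-carboxylate | O[C@@H]1C[C@H]2[C@@H](/C=C/CC[C@H](O[Si](C)(C)C(C)(C)C)CCC)CCC[C@H]2N(C(=O)OCc3ccccc3)[C@@H]1C | intermediate
18 | (2R,3R,4aS,5S,8aR)-5-[(5R)-5-{[tert-butyl(dimethyl)silyl]oxy}octyl]-2-methyldecahydroquinolin-3-ol | O[C@@H]1C[C@H]2[C@@H](CCCC[C@H](O[Si](C)(C)C(C)(C)C)CCC)CCC[C@H]2N[C@@H]1C | intermediate (not isolated)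
19 | tert-butyl (2R,3R,4aS,5S,8aR)-5-[(5R)-5-{[tert-butyl(dimethyl)silyl]oxy}octyl]-3-hydroxy-2-methyloctahydroquinoline-1(2H)-carboxylate | O[C@@H]1C[C@H]2[C@@H](CCCC[C@H](O[Si](C)(C)C(C)(C)C)CCC)CCC[C@H]2N(C(=O)OC(C)(C)C)[C@@H]1C | intermediate
20 | (2E,4E)-octa-2,4-dienoic acid | CCC/C=C/C=C/C(=O)O | starting material
21 | (2E,4E)-octa-2,4-dienoic 2,4,6-trichlorobenzoic anhydride | CCC/C=C/C=C/C(=O)OC(=O)c1c(Cl)cc(Cl)cc1Cl | intermediate (not isolated)
22 | tert-butyl (2R,3R,4aS,5S,8aR)-5-[(5R)-5-{[tert-butyl(dimethyl)silyl]oxy}octyl]-2-methyl-3-{[(2E,4E)-octa-2,4-dienoyl]oxy}octahydroquinoline-1(2H)-carboxylate | CCC/C=C/C=C/C(=O)O[C@@H]1C[C@H]2[C@@H](CCCC[C@H](O[Si](C)(C)C(C)(C)C)CCC)CCC[C@H]2N(C(=O)OC(C)(C)C)[C@@H]1C | intermediate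
23 | (2R,3R,4aS,5S,8aR)-5-[(5R)-5-hydroxyoctyl]-2-methyldecahydroquinolin-3-yl (2E,4E)-octa-2,4-dienoate | CCC/C=C/C=C/C(=O)O[C@@H]1C[C@H]2[C@@H](CCCC[C@H](O)CCC)CCC[C@H]2N[C@@H]1C | target

**Step count**

Total: 14 steps. Longest linear sequence: 12 steps (steps 1 to 6 and 9 to 14, from cyclohex-2-en-1-one).

**Steps most likely to fail**

1. Step 9 (proposed new method). The cyclobutene may be lost to ring-opening oligomerisation, or the cascade may stop half-way (side chain coupled but ring A not closed, or the reverse). The fallback runs the three metathesis events one at a time, each a known reaction; it sets out from 11 and comes back at 15. Compound 11 is opened with ethene (1 atm) and RuCl2(PCy3)2(=CHPh) (first-generation Grubbs catalyst), which leaves the 1,1-disubstituted silyl enol ether alone, to give benzyl N-[(1R,2S,3R)-2,3-diethenylcyclohexyl]-N-{(2R)-3-[(triethylsilyl)oxy]but-3-en-2-yl}carbamate F1. Ring-closing metathesis of this triene with RuCl2(H2IMes)(PCy3)(=CHPh) (second-generation Grubbs catalyst) in dilute toluene joins the C4 vinyl group to the enol ether and should give benzyl (2R,4aR,5R,8aR)-5-ethenyl-2-methyl-3-[(triethylsilyl)oxy]-4a,5,6,7,8,8a-hexahydroquinoline-1(2H)-carboxylate F2. Cross-metathesis of its vinyl group with an excess of 14 and RuCl2(H2IMes)(=CH-C6H4-2-O-i-Pr) then returns to 15.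

2. Step 2. Hydride delivery to the iminium may show poor facial selectivity, or the two diastereomers that arise from the racemic ketone may not separate. The fallback sets the C–N centre under auxiliary control and attaches the alanine unit by SN2; it sets out from 2 and comes back at 5. Ketone 2 is condensed with (R)-2-methylpropane-2-sulfinamide and Ti(OEt)4 to (R)-N-[(1S,6R)-bicyclo[4.2.0]oct-7-en-2-ylidene]-2-methylpropane-2-sulfinamide F3 (with its ring-enantiomeric diastereomer). Reduction with NaBH4 or LiBH(s-Bu)3, which reduce such imines with opposite sense (the one that reinforces convex-face attack is used), followed by separation of the diastereomers, should give (R)-N-[(1S,2R,6R)-bicyclo[4.2.0]oct-7-en-2-yl]-2-methylpropane-2-sulfinamide F4. HCl in methanol removes the auxiliary to give (1S,2R,6R)-bicyclo[4.2.0]oct-7-en-2-amine F5. This amine is alkylated in CH2Cl2 at low temperature with methyl (2S)-2-{[(trifluoromethyl)sulfonyl]oxy}propanoate F6 (made from commercial methyl (S)-lactate, Tf2O and 2,6-lutidine); the displacement goes with inversion and gives 5.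

3. Step 11. Hydride may add to the wrong face of C3, so that the alcohol trans to the C2 methyl predominates. The fallback keeps that epimer and corrects C3 when the ester is made; it sets out from 16 and comes back at 22. The reduction then delivers benzyl (2R,3S,4aS,5R,8aR)-5-[(1E,5R)-5-{[tert-butyl(dimethyl)silyl]oxy}oct-1-en-1-yl]-3-hydroxy-2-methyloctahydroquinoline-1(2H)-carboxylate F7. Hydrogenation over Pd/C with Boc2O, as in step 12, passes through (2R,3S,4aS,5S,8aR)-5-[(5R)-5-{[tert-butyl(dimethyl)silyl]oxy}octyl]-2-methyldecahydroquinolin-3-ol F8 and gives tert-butyl (2R,3S,4aS,5S,8aR)-5-[(5R)-5-{[tert-butyl(dimethyl)silyl]oxy}octyl]-3-hydroxy-2-methyloctahydroquinoline-1(2H)-carboxylate F9. Mitsunobu esterification of this alcohol with 20 (PPh3, diisopropyl azodicarboxylate, toluene) inverts C3 and gives 22 directly.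

**Further compounds**

F1 | step 9 | benzyl N-[(1R,2S,3R)-2,3-diethenylcyclohexyl]-N-{(2R)-3-[(triethylsilyl)oxy]but-3-en-2-yl}carbamate | C=C(O[Si](CC)(CC)CC)[C@@H](C)N(C(=O)OCc1ccccc1)[C@@H]1CCC[C@H](C=C)[C@@H]1C=C
F2 | step 9 | benzyl (2R,4aR,5R,8aR)-5-ethenyl-2-methyl-3-[(triethylsilyl)oxy]-4a,5,6,7,8,8a-hexahydroquinoline-1(2H)-carboxylate | CC[Si](CC)(CC)OC1=C[C@H]2[C@@H](C=C)CCC[C@H]2N(C(=O)OCc3ccccc3)[C@@H]1C
F3 | step 2 | (R)-N-[(1S,6R)-bicyclo[4.2.0]oct-7-en-2-ylidene]-2-methylpropane-2-sulfinamide | CC(C)(C)[S@@](=O)N=C1CCC[C@@H]2C=C[C@H]12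
F4 | step 2 | (R)-N-[(1S,2R,6R)-bicyclo[4.2.0]oct-7-en-2-yl]-2-methylpropane-2-sulfinamide | CC(C)(C)[S@@](=O)N[C@@H]1CCC[C@@H]2C=C[C@H]12
F5 | step 2 | (1S,2R,6R)-bicyclo[4.2.0]oct-7-en-2-amine | N[C@@H]1CCC[C@@H]2C=C[C@H]12
F6 | step 2 | methyl (2S)-2-{[(trifluoromethyl)sulfonyl]oxy}propanoate | COC(=O)[C@H](C)OS(=O)(=O)C(F)(F)F
F7 | step 11 | benzyl (2R,3S,4aS,5R,8aR)-5-[(1E,5R)-5-{[tert-butyl(dimethyl)silyl]oxy}oct-1-en-1-yl]-3-hydroxy-2-methyloctahydroquinoline-1(2H)-carboxylate | O[C@H]1C[C@H]2[C@@H](/C=C/CC[C@H](O[Si](C)(C)C(C)(C)C)CCC)CCC[C@H]2N(C(=O)OCc3ccccc3)[C@@H]1C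
F8 | step 11 | (2R,3S,4aS,5S,8aR)-5-[(5R)-5-{[tert-butyl(dimethyl)silyl]oxy}octyl]-2-methyldecahydroquinolin-3-ol | O[C@H]1C[C@H]2[C@@H](CCCC[C@H](O[Si](C)(C)C(C)(C)C)CCC)CCC[C@H]2N[C@@H]1C
F9 | step 11 | tert-butyl (2R,3S,4aS,5S,8aR)-5-[(5R)-5-{[tert-butyl(dimethyl)silyl]oxy}octyl]-3-hydroxy-2-methyloctahydroquinoline-1(2H)-carboxylate | O[C@H]1C[C@H]2[C@@H](CCCC[C@H](O[Si](C)(C)C(C)(C)C)CCC)CCC[C@H]2N(C(=O)OC(C)(C)C)[C@@H]1C
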